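Locants used throughout: atoms are numbered along the target SMILES from the acetoxy carbon, C1(OAc), C2, C3(CH3), O4, C5, C6, C7(Br), C8(CH3)2, O9, C10(CH3), C11, C12, C13(OH).

## Analysis of the target

- **Ring system.** The cyclohexane C1–C2–C3–C13–C12–C11 is bridged 1,4 by O4–C5–C10, giving a 2-oxabicyclo[3.2.2]nonane. Ring A (C5–C6–C7–C8–O9–C10, a tetrahydropyran) is cis-fused to the oxepane along C5–C10.
- **Stereocentres.** There are seven: 1S, 3R, 5S, 7S, 10S, 11R, 13R. The C1 acetate is cis to the C11–C10 bond (syn to the oxa bridge). The C13 hydroxyl is trans to the C3–O4 bond (anti to the bridge). On ring A the C10 methyl and H5 are cis, and bromine is trans to C11 across the ring.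
- **Sensitive groups.** A secondary acetate sits in the same molecule as a free secondary alcohol. The secondary bromide is neopentyl-like and can eliminate. The ether carbons C3, C8 and C10 are fully substituted and can ionise in strong acid.
- **What makes it hard.** The C5 oxygen must go to C3 and the C10 oxygen to C8 without crossing: a free C10 hydroxyl would close the easier six-membered cineole-type ether onto C3. The quaternary C10 must be set next to C5, and the C1 and C13 oxygens must be told apart at the end.
- **Feature the strategy rests on.** In the carbocycle, oxygen on C1 is cis to the C10 branch on C11, and a methyl sits on C3, 1,3 to C1. This is the endo, ortho adduct of a 1-oxy-3-methylbutadiene with a vinyl ketone whose carbonyl carbon is C10. The C2=C3 alkene left by the cycloaddition is the handle for both the C13 hydroxyl and the C3–O4 bond.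

## Retrosynthetic reasoning

**Ester endgame (20 back to 16).** Once ring A is closed, the only oxygens still to be adjusted are C1 (silyl ether) and C13 (free hydroxyl) in 16. The acetate must end on C1 alone, so C13 is capped first as a chloroacetate (17), the silyl ether is removed (18), C1 is acetylated (19), and the chloroacetate is taken off selectively to give 20. No selectivity between two free secondary hydroxyls is ever asked for.

**Ring A (16 back to 15, then to 13 and 14).** The C8–O9 and C7–Br bonds are cut together, which is a bromoetherification of prenyl alcohol 15 by its tertiary C10 hydroxyl. It is placed late because the bromide is the most fragile group and the electron-rich prenyl alkene must not be present while the ring alkene is functionalised. The forward step must close 6-endo at the tertiary carbon C8 and place bromine trans to C11. The C7=C8 bond of 15 is cut by cross-metathesis into the vinyl compound 13 and 14. The vinyl group is carried through the earlier steps because it is much less nucleophilic than the ring alkene.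

**C10 methyl (13 back to 11 and 12).** The C10–CH3 bond is formed on the bicyclic ketone 11, not on an open-chain ketone such as 8 or 9, for two reasons.
- A Cram-chelate addition through the C5 oxygen of 8 or 9 would deliver methyl anti to the C5 allyl group. In the target, with O9 and O4 eclipsed, the methyl eclipses C6, so chelation control gives the C10 epimer.
- A free tertiary C10 hydroxyl on the open chain would capture C3 in a six-membered 2-oxabicyclo[2.2.2]octane ether in preference to the seven-membered closure wanted from the C5 hydroxyl.

In 11 both problems vanish. The C1 silyloxy group and the C5 allyl group lie on the same face of the C10 carbonyl, so 12 should add from the opposite face and give 10S.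

**Oxa bridge (11 back to 9 through 10).** The C3–O4 bond is cut, which is a Markovnikov, anti alkoxymercuration of the C2=C3 alkene by the C5 hydroxyl. Only an oxygen delivered from the face that carries the C11 side chain can reach C3, so the tether sets C3. The mercury left at C2 (in 10) is removed by a radical reduction that spares the ketone.

**C13 oxygen (9 back to 8).** The C13–O bond is cut by an ene-type allylic oxidation. It must precede the bridge closure because it needs the alkene. It should take the ring CH2 at the more substituted alkene terminus, on the face away from the two ring substituents.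

**Carbocycle (8 back to 2 and 7), the key disconnection.** The C1–C11 and C12–C13 bonds are cut. This is the only disconnection that makes the ring, both ring stereocentres and the C2=C3 alkene at once from two small pieces, one of which (7) already carries C5 in its final configuration together with the hydroxyl that later becomes O4. The forward reaction has to be ortho-regioselective, endo, and face-selective on the chelated enone. The face needed is the one syn to the C5 allyl group, so the chiral ligand, not the substrate, must decide.

**Precursors.** Enone 7 comes from Weinreb amide 5 and 6 (C10–vinyl bond). 5 comes from hydroxy acid 4 and that from the amino acid 3, which supplies C5 as S. Diene 2 comes from enal 1 in one step.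

## Alternatives that were turned down

**Alternative 1:** ring expansion of a cineole-type ether.
- *Disconnection:* O4–C5 and O9–C10 together. The precursor is the 2-oxabicyclo[2.2.2]octane A2, whose ether oxygen joins C3 and C10. C10 carries the chain C5(OMs)–C6–C7(Br)–C8(OH)(CH3)2.
- *Forward key step:* in an ionising, weakly nucleophilic alcohol the ether oxygen displaces the neighbouring mesylate to give a three-membered oxonium ion. The C8 hydroxyl opens it at the tertiary carbon C10 to give A1.
- *For:* both C5 and C10 are set stereospecifically by inversion. Two rings change in one step. It uses the easy six-membered closure that the chosen route has to avoid. On the security of C10 it is stronger than the chosen route, which relies on a facial preference.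
- *Against:* A2 needs C5, C7 and C10 set on an open chain before the key step, which means many more steps. The oxonium ion can also be opened by the C8 hydroxyl at C5 (five-membered ring), can lose a proton, or can be bypassed by direct displacement of the mesylate.
- *Comparison:* the chosen strategy offers a short precursor and places its main risk at step 5 of 14, not near the end.

**Alternative 2:** ring A from a furan by anodic Achmatowicz reaction.
- *Disconnection:* C8–O9. The precursor is the 5-methylfuryl carbinol A4, which has a C3=C13 ring alkene.
- *Forward key step:* anodic 2,5-dimethoxylation in methanol, then aqueous acid, opens the furan to the ene-dione. The C10 hydroxyl closes on C8 to give hydroxypyranone A3.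
- *For:* the key reaction itself is more dependable and more scalable than the cycloaddition, and it uses no chemical oxidant.
- *Against:* A3 has C8 as a hemiketal with one methyl, C6=C7 as an enone and C5 as a ketone. Ring A then still needs a second methyl at C8, bromine at C7, reduction at C5 and C6, and a later bridge closure to C3. The carbocycle stereochemistry has to come from elsewhere, and the p-methoxybenzyl ether and ring alkene compete at the anode.
- *Comparison:* the chosen route installs the geminal methyls and the bromine in one bromoetherification and takes C5 from a commercial amino acid.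

**Alternative 3:** oxonium ylide [2,3]-shift.
- *Disconnection:* O4–C5 and C5–C6. The precursor is diazoketone A6, with a tertiary allyl ether on C3 cis to the C11 diazoacetyl group.
- *Forward key step:* Rh2(OAc)4 or Cu(CF3COCHCOCF3)2 generates the carbenoid, the ether oxygen adds, and the allyl group migrates to C5 to give A5.
- *For:* ring and C5–C6 bond form in one step. A5 is the triisopropylsilyl ether of ketone 11, so the later steps would be shared. It avoids mercury and the mismatched facial problem of the chosen key step, and on those points it is stronger.
- *Against:* it needs a hindered tertiary allyl ether with C3 already set cis to C11. Seven-membered ylide formation competes with C–H insertion and cyclopropanation. The shift must place the allyl group on the more crowded side of the bridge.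
- *Comparison:* the chosen route sets C3 through the tether and takes C5 from the chiral pool.

Key step: step 5

Assumption: the facial sense of the copper bis(oxazoline) catalyst is assigned from the square-planar chelate model, and both enantiomers of allylglycine and of the ligand are taken as purchasable.

## Route

Step 1
Reactants: 1 3-methylbut-2-enal
Product: 2 (E)-1-(tert-butyldimethylsilyloxy)-3-methylbuta-1,3-diene
Conditions: TBSOTf, Et3N, Et2O, 0 °C → rt; distil
Reagents that add atoms: tert-butyldimethylsilyl triflate, CC(C)(C)[Si](C)(C)OS(=O)(=O)C(F)(F)F
Why: Vinylogous enol silylation: the silyl triflate activates the aldehyde oxygen and triethylamine removes a γ-proton; the s-trans enal leads to the (E)-dienol ether, whose geometry the endo cycloaddition later turns into the cis C1/C11 pair.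

Step 2
Reactants: 3 (S)-2-aminopent-4-enoic acid (L-allylglycine)
Product: 4 (S)-2-hydroxypent-4-enoic acid
Conditions: NaNO2, 1 M H2SO4 (aq), 0 °C → rt
Reagents that add atoms: water, O
Why: Diazotisation of an α-amino acid; the carboxylate expels N2 to an α-lactone that water reopens, so two inversions give net retention and the (S) carbinol that becomes C5.

Step 3
Reactants: 4 (S)-2-hydroxypent-4-enoic acid
Product: 5 (S)-2-hydroxy-N-methoxy-N-methylpent-4-enamide
Conditions: MeNHOMe·HCl, EDC·HCl, HOBt, N-methylmorpholine, CH2Cl2, 0 °C → rt
Reagents that add atoms: N,O-dimethylhydroxylamine hydrochloride, CNOC.Cl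
Why: Carbodiimide/HOBt amidation; the amine is far more nucleophilic than the secondary hydroxyl, and the stereocentre is not expected to racemise under these conditions.

Step 4
Reactants: 5 (S)-2-hydroxy-N-methoxy-N-methylpent-4-enamide; 6 vinylmagnesium bromide
Product: 7 (S)-4-hydroxyhepta-1,6-dien-3-one
Conditions: CH2=CHMgBr (3 equiv), THF, −78 → 0 °C; inverse quench into cold 1 M HCl
Reagents that add atoms: none
Why: Weinreb ketone synthesis on the magnesium alkoxide of 5: the N-methoxy chelate holds the tetrahedral adduct until the quench, so one vinyl group is delivered; quenching into acid protonates the released amine before it can add to the enone, and C5 is untouched.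

Step 5
Reactants: 2 (E)-1-(tert-butyldimethylsilyloxy)-3-methylbuta-1,3-diene; 7 (S)-4-hydroxyhepta-1,6-dien-3-one
Product: 8 (2S)-1-[(1R,2S)-2-(tert-butyldimethylsilyloxy)-4-methylcyclohex-3-en-1-yl]-2-hydroxypent-4-en-1-one (target locants 1S,5S,11R)
Conditions: Cu(OTf)2 (10 mol %), (R,R)-2,2'-isopropylidenebis(4-tert-butyl-2-oxazoline) (11 mol %), 4 Å molecular sieves, CH2Cl2, −40 → −20 °C
Reagents that add atoms: none
Why: The ketone and α'-hydroxyl of 7 bind the divalent copper bis(oxazoline) complex as a five-membered chelate, which lowers the enone LUMO and holds it s-cis, and diene 2 then adds in a concerted, asynchronous [4+2] cycloaddition with the C12–C13 bond ahead of the C1–C11 bond. The closest known reaction type is the Cu(OTf)2–bis(oxazoline)-catalysed Diels–Alder reaction of α'-hydroxy enones with acyclic dienes, together with the same catalyst family acting on 1-oxygenated dienes. The carbocycle is closed by this single suprafacial [4+2] event (six-membered, both σ bonds in one step), leaving the C2=C3 alkene. Regiochemistry: the 1-silyloxy and 3-methyl groups both put the largest HOMO coefficient on the unsubstituted diene terminus (C13), which bonds to the enone β-carbon C12, so the acyl group ends on C11 next to C1. The C1/C11 relationship comes from the endo transition state, with the chelated carbonyl under the diene, which turns the (E) geometry of 2 into cis silyloxy and acyl groups. The absolute sense (1S,11R) comes from the ligand: on the square-planar model the tert-butyl group of the (R,R) ligand beside the bound carbonyl covers one enone face and the diene adds to the other, which is the face that also carries the C5 allyl group. C5 is not touched, but on its own it would send the diene anti to its allyl group, so this is the mismatched pairing and the step needs ligand control to override the substrate; this is reasonable because the obstacle on the reacting face is only a CH2 group, no larger than the methyl that gem-dimethyl α'-hydroxy enones carry on that face in their face-selective cycloadditions. Low temperature and sieves are there to suppress silyl transfer to the free hydroxyl, hydrolysis of 2 and loss of silanol from the β-silyloxy ketone product.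

Step 6
Reactants: 8 (2S)-1-[(1R,2S)-2-(tert-butyldimethylsilyloxy)-4-methylcyclohex-3-en-1-yl]-2-hydroxypent-4-en-1-one
Product: 9 (2S)-1-[(1R,2S,5R)-2-(tert-butyldimethylsilyloxy)-5-hydroxy-4-methylcyclohex-3-en-1-yl]-2-hydroxypent-4-en-1-one (target locants 1S,5S,11R,13R)
Conditions: SeO2 (0.5 equiv), t-BuOOH (2 equiv), CH2Cl2, 0 °C → rt
Reagents that add atoms: selenium dioxide, O=[Se]=O; tert-butyl hydroperoxide, CC(C)(C)OO
Why: Selenium dioxide ene reaction at the trisubstituted alkene (Se to C2, hydrogen taken from the ring CH2 on the more substituted terminus) followed by [2,3]-sigmatropic shift returns the C2=C3 alkene and puts oxygen on C13. Se and O stay on one face, and the face anti to the C1 silyloxy group and the C11 side chain is the open one, so the hydroxyl should arrive trans to both (13R). Substoichiometric SeO2 with the hydroperoxide keeps the product at the alcohol stage.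

Step 7
Reactants: 9 (2S)-1-[(1R,2S,5R)-2-(tert-butyldimethylsilyloxy)-5-hydroxy-4-methylcyclohex-3-en-1-yl]-2-hydroxypent-4-en-1-one
Product: 11 (1R,3S,5R,6S,8R)-3-allyl-6-(tert-butyldimethylsilyloxy)-8-hydroxy-1-methyl-2-oxabicyclo[3.2.2]nonan-4-one (target locants 1S,3R,5S,11R,13R), via C2-mercurated bridged ether 10 (not isolated)
Conditions: Hg(OCOCF3)2 (1.1 equiv), CH2Cl2, −20 °C; then n-Bu3SnH (2.5 equiv), THF, 0 °C → rt
Reagents that add atoms: none
Why: Intramolecular alkoxymercuration: the mercurinium ion forms on the alkene face anti to the C1 silyloxy group, and the C5 hydroxyl, held under the ring by the axial C11 acyl chain, opens it anti at the tertiary carbon C3 (7-exo, Markovnikov), which fixes C3 as R. Mercuration of the vinyl group is reversible and has no hydroxyl within reach of a five- or six-membered closure. The tin hydride replaces mercury at C2 by hydrogen through the alkyl radical and, unlike NaBH4, leaves the C10 ketone alone.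

Step 8
Reactants: 11 (1R,3S,5R,6S,8R)-3-allyl-6-(tert-butyldimethylsilyloxy)-8-hydroxy-1-methyl-2-oxabicyclo[3.2.2]nonan-4-one; 12 methylmagnesium bromide
Product: 13 (1R,3S,4S,5R,7R,9S)-3-allyl-9-(tert-butyldimethylsilyloxy)-1,4-dimethyl-2-oxabicyclo[3.2.2]nonane-4,7-diol (target locants 1S,3R,5S,10S,11R,13R)
Conditions: MeMgBr (4 equiv), THF, −78 → −40 °C; aqueous work-up
Reagents that add atoms: none
Why: Grignard addition under steric control of the bicycle: the face of the C10 carbonyl turned toward the C1–C2 bridge is covered by the C1 silyloxy group (which points at the oxa bridge) and by the C5 allyl group, so methyl should enter from the C12–C13 side and leave the new hydroxyl on the allyl side (10S), cis to the future ring A. The first equivalent is spent on the C13 hydroxyl, and C11 is a bridgehead, so only enolisation toward C5 has to be outrun at low temperature.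

Step 9
Reactants: 13 (1R,3S,4S,5R,7R,9S)-3-allyl-9-(tert-butyldimethylsilyloxy)-1,4-dimethyl-2-oxabicyclo[3.2.2]nonane-4,7-diol; 14 2-methylbut-2-ene
Product: 15 (1R,3S,4S,5R,7R,9S)-9-(tert-butyldimethylsilyloxy)-1,4-dimethyl-3-(3-methylbut-2-en-1-yl)-2-oxabicyclo[3.2.2]nonane-4,7-diol
Conditions: second-generation Grubbs catalyst RuCl2(=CHPh)(H2IMes)(PCy3) (5 mol %), 2-methylbut-2-ene (excess), CH2Cl2, 40 °C
Reagents that add atoms: none
Why: Olefin cross-metathesis of the terminal alkene with excess 2-methylbut-2-ene caps the chain as the prenyl group and releases propene; the trisubstituted product does not re-enter the cycle, and free hydroxyls are tolerated.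

Step 10
Reactants: 15 (1R,3S,4S,5R,7R,9S)-9-(tert-butyldimethylsilyloxy)-1,4-dimethyl-3-(3-methylbut-2-en-1-yl)-2-oxabicyclo[3.2.2]nonane-4,7-diol
Product: 16 C1 tert-butyldimethylsilyl ether of the deacetyl target (tricycle with C7 bromide and free C13 hydroxyl; 1S,3R,5S,7S,10S,11R,13R)
Conditions: 2,4,4,6-tetrabromocyclohexa-2,5-dienone (1.1 equiv), MeNO2, 0 °C → rt, dark
Reagents that add atoms: 2,4,4,6-tetrabromocyclohexa-2,5-dienone, O=C1C(Br)=CC(Br)(Br)C=C1Br
Why: Bromoetherification: the bromonium ion of the electron-rich prenyl alkene is opened anti by the tertiary C10 hydroxyl at the tertiary carbon C8 (6-endo, Markovnikov), closing ring A. In the chair transition state bromine and the bulky C11 branch of C10 are equatorial (C10 methyl axial) on the oxepane conformer that keeps the C5–C6 bond pseudo-equatorial, which corresponds to 7S. The C13 hydroxyl cannot reach the bromonium ion in a ring smaller than seven.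

Step 11
Reactants: 16 C1 tert-butyldimethylsilyl ether of the deacetyl target
Product: 17 C1 tert-butyldimethylsilyl ether C13 chloroacetate of the deacetyl target
Conditions: (ClCH2CO)2O, pyridine, DMAP (cat.), CH2Cl2, 0 °C
Reagents that add atoms: chloroacetic anhydride, ClCC(=O)OC(=O)CCl
Why: Acylation of the only free hydroxyl (C13) as a chloroacetate, an ester that can later be removed without touching an acetate.

Step 12
Reactants: 17 C1 tert-butyldimethylsilyl ether C13 chloroacetate of the deacetyl target
Product: 18 C13 chloroacetate of the deacetyl target (free C1 hydroxyl)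
Conditions: HF·pyridine, pyridine, THF, 0 °C → rt
Reagents that add atoms: none
Why: Acidic fluoride cleaves the Si–O bond; the chloroacetate, the bromide and the tertiary ethers are stable to it, whereas basic fluoride would endanger the chloroacetate.

Step 13
Reactants: 18 C13 chloroacetate of the deacetyl target
Product: 19 C13 chloroacetate of the target (C1 acetate)
Conditions: Ac2O, pyridine, DMAP (cat.), CH2Cl2, rt
Reagents that add atoms: acetic anhydride, CC(=O)OC(C)=O
Why: DMAP-catalysed acetylation of the now unique free hydroxyl at C1.

Step 14
Reactants: 19 C13 chloroacetate of the target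
Product: 20 target (C1 acetate, C13 hydroxyl; 1S,3R,5S,7S,10S,11R,13R)
Conditions: thiourea, NaHCO3, EtOH, 50 °C
Reagents that add atoms: none
Why: Thiourea alkylates at the chloromethyl carbon and the isothiouronium nitrogen then cyclises onto the ester carbonyl, releasing the C13 hydroxyl; a plain acetate has no such handle and stays, and the hindered secondary bromide is not displaced.

## Compound list

1 | 3-methylbut-2-enal | CC(C)=CC=O | starting material
2 | (E)-1-(tert-butyldimethylsilyloxy)-3-methylbuta-1,3-diene | CC(=C)/C=C/O[Si](C)(C)C(C)(C)C | intermediate
3 | (S)-2-aminopent-4-enoic acid (L-allylglycine) | N[C@@H](CC=C)C(=O)O | starting material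
4 | (S)-2-hydroxypent-4-enoic acid | O[C@@H](CC=C)C(=O)O | intermediate
5 | (S)-2-hydroxy-N-methoxy-N-methylpent-4-enamide | CON(C)C(=O)[C@@H](O)CC=C | intermediate
6 | vinylmagnesium bromide | C=C[Mg]Br | starting material
7 | (S)-4-hydroxyhepta-1,6-dien-3-one | C=CC(=O)[C@@H](O)CC=C | intermediate
8 | (2S)-1-[(1R,2S)-2-(tert-butyldimethylsilyloxy)-4-methylcyclohex-3-en-1-yl]-2-hydroxypent-4-en-1-one | CC(C)(C)[Si](C)(C)O[C@H]1C=C(C)CC[C@H]1C(=O)[C@@H](O)CC=C | intermediate
9 | (2S)-1-[(1R,2S,5R)-2-(tert-butyldimethylsilyloxy)-5-hydroxy-4-methylcyclohex-3-en-1-yl]-2-hydroxypent-4-en-1-one | CC(C)(C)[Si](C)(C)O[C@H]1C=C(C)[C@H](O)C[C@H]1C(=O)[C@@H](O)CC=C | intermediate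
10 | C2-(trifluoroacetoxymercurio) derivative of 11, mercury anti to the C3–O4 bond | CC(C)(C)[Si](C)(C)O[C@H]1[C@H]([Hg]OC(=O)C(F)(F)F)[C@@]2(C)O[C@@H](CC=C)C(=O)[C@@H]1C[C@H]2O | intermediate
11 | (1R,3S,5R,6S,8R)-3-allyl-6-(tert-butyldimethylsilyloxy)-8-hydroxy-1-methyl-2-oxabicyclo[3.2.2]nonan-4-one | CC(C)(C)[Si](C)(C)O[C@H]1C[C@@]2(C)O[C@@H](CC=C)C(=O)[C@@H]1C[C@H]2O | intermediate
12 | methylmagnesium bromide | C[Mg]Br | starting material
13 | (1R,3S,4S,5R,7R,9S)-3-allyl-9-(tert-butyldimethylsilyloxy)-1,4-dimethyl-2-oxabicyclo[3.2.2]nonane-4,7-diol | CC(C)(C)[Si](C)(C)O[C@H]1C[C@@]2(C)O[C@@H](CC=C)[C@@](C)(O)[C@@H]1C[C@H]2O | intermediate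
14 | 2-methylbut-2-ene | CC=C(C)C | starting material
15 | (1R,3S,4S,5R,7R,9S)-9-(tert-butyldimethylsilyloxy)-1,4-dimethyl-3-(3-methylbut-2-en-1-yl)-2-oxabicyclo[3.2.2]nonane-4,7-diol | CC(C)(C)[Si](C)(C)O[C@H]1C[C@@]2(C)O[C@@H](CC=C(C)C)[C@@](C)(O)[C@@H]1C[C@H]2O | intermediate
16 | C1 tert-butyldimethylsilyl ether of the deacetyl target | CC(C)(C)[Si](C)(C)O[C@H]1C[C@@]2(C)O[C@H]3C[C@H](Br)C(C)(C)O[C@@]3(C)[C@@H]1C[C@H]2O | intermediate
17 | C1 tert-butyldimethylsilyl ether C13 chloroacetate of the deacetyl target | CC(C)(C)[Si](C)(C)O[C@H]1C[C@@]2(C)O[C@H]3C[C@H](Br)C(C)(C)O[C@@]3(C)[C@@H]1C[C@H]2OC(=O)CCl | intermediate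
18 | C13 chloroacetate of the deacetyl target | O[C@H]1C[C@@]2(C)O[C@H]3C[C@H](Br)C(C)(C)O[C@@]3(C)[C@@H]1C[C@H]2OC(=O)CCl | intermediate
19 | C13 chloroacetate of the target | CC(=O)O[C@H]1C[C@@]2(C)O[C@H]3C[C@H](Br)C(C)(C)O[C@@]3(C)[C@@H]1C[C@H]2OC(=O)CCl | intermediate
20 | target CNP0247588.2 | CC(=O)O[C@H]1C[C@@]2(C)O[C@H]3C[C@H](Br)C(C)(C)O[C@@]3(C)[C@@H]1C[C@H]2O | target

## Step count and weak points

Total: 14 steps. Longest linear sequence: 13 steps (steps 2–14, from 3). The diene branch is one step.

**Step 5 (key step).** The most likely failure is erosion of π-facial selectivity, because the C5 stereocentre and the ligand direct the diene to opposite faces. Silyl transfer from 2 to the free hydroxyl, or loss of silanol from the adduct on the Lewis acid, would lower the throughput further. The fallback keeps the cycloaddition but makes substrate and ligand cooperate; it sets out from diene 2 and returns at 8. D-Allylglycine F1 is taken through the reactions of steps 2–4 (hydroxy acid F2, Weinreb amide F3) to the (R)-hydroxy enone F4. With the same (R,R) ligand the diene then adds anti to the allyl group, giving the same ring configuration in the C5 epimer F5. Mitsunobu esterification with chloroacetic acid (PPh3, diisopropyl azodicarboxylate, toluene, 0 °C) inverts the activated α-keto carbinol to the (5S) chloroacetate F6. Thiourea/NaHCO3 in ethanol then releases 8 without a base strong enough to epimerise C11.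

**Step 7 (bridge closure).** The seven-membered closure may be slow. The divalent mercury salt may then be diverted by the vinyl group or the ketone oxygen, the C5 hydroxyl may close a six-membered ring onto C2, or the acid released may ionise the allylic silyl ether. The fallback runs from 9 to 11 with an electrophile whose alkene preference is electronic. N-(Phenylselanyl)phthalimide with catalytic camphorsulfonic acid (CH2Cl2, −78 → 0 °C) should give the C2 phenylselenide F7 by the same anti, Markovnikov closure. n-Bu3SnH/AIBN in toluene at 80 °C then removes selenium.

**Step 6 (allylic oxidation).** Oxidation may spread to the C3 methyl group, run on to the enone, or attack the free α-ketol; the face selectivity is argued from conformation only. The fallback runs from 8 to 9 with the ketol masked. Et3SiCl/imidazole gives the C5 triethylsilyl ether F8. The same SeO2/t-BuOOH oxidation gives allylic alcohol F9. PPTS in methanol at 0 °C removes the triethylsilyl group ahead of the tert-butyldimethylsilyl group.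

**Step 10 (bromoetherification).** Five-membered closure at C7 (leaving a tertiary bromide) and formation of the C7 epimer through the other chair are the likely leaks, as is usual for this ring type. The fallback runs from 15 to 16 in two stages. Hg(OCOCF3)2 in MeNO2 at 0 °C, then aqueous KBr, should settle by reversible mercuricyclisation on the six-membered Markovnikov ether with mercury equatorial, the organomercuric bromide F10. Br2/LiBr in pyridine under O2 then replaces mercury by bromine with retention.

**Step 8 (methyl addition).** Enolisation toward C5 would return ketone and epimerise C5, whose allyl group sits on the more crowded side. Pre-complexing the Grignard reagent with CeCl3 is the first adjustment. The fallback runs from 11 to 13 with a different nucleophile. Dimethylsulfonium methylide (Me3SI, n-BuLi, THF, −10 °C) adds irreversibly from the same open face to give the spiro-epoxide F11. LiEt3BH in THF opens it at the methylene carbon.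

## Further compounds

F1 | step 5 | (R)-2-aminopent-4-enoic acid (D-allylglycine) | N[C@H](CC=C)C(=O)O
F2 | step 5 | (R)-2-hydroxypent-4-enoic acid | O[C@H](CC=C)C(=O)O
F3 | step 5 | (R)-2-hydroxy-N-methoxy-N-methylpent-4-enamide | CON(C)C(=O)[C@H](O)CC=C
F4 | step 5 | (R)-4-hydroxyhepta-1,6-dien-3-one | C=CC(=O)[C@H](O)CC=C
F5 | step 5 | C5 epimer of 8, (2R)-1-[(1R,2S)-2-(tert-butyldimethylsilyloxy)-4-methylcyclohex-3-en-1-yl]-2-hydroxypent-4-en-1-one | CC(C)(C)[Si](C)(C)O[C@H]1C=C(C)CC[C@H]1C(=O)[C@H](O)CC=C
F6 | step 5 | C5 chloroacetate of 8 | CC(C)(C)[Si](C)(C)O[C@H]1C=C(C)CC[C@H]1C(=O)[C@@H](OC(=O)CCl)CC=C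
F7 | step 7 | C2 phenylselanyl derivative of 11, selenium anti to the C3–O4 bond | CC(C)(C)[Si](C)(C)O[C@H]1[C@H]([Se]c3ccccc3)[C@@]2(C)O[C@@H](CC=C)C(=O)[C@@H]1C[C@H]2O
F8 | step 6 | C5 triethylsilyl ether of 8 | CC(C)(C)[Si](C)(C)O[C@H]1C=C(C)CC[C@H]1C(=O)[C@@H](O[Si](CC)(CC)CC)CC=C
F9 | step 6 | C5 triethylsilyl ether of 9 | CC(C)(C)[Si](C)(C)O[C@H]1C=C(C)[C@H](O)C[C@H]1C(=O)[C@@H](O[Si](CC)(CC)CC)CC=C
F10 | step 10 | C7 bromomercurio analogue of 16 | CC(C)(C)[Si](C)(C)O[C@H]1C[C@@]2(C)O[C@H]3C[C@H]([Hg]Br)C(C)(C)O[C@@]3(C)[C@@H]1C[C@H]2O
F11 | step 8 | C10 spiro-epoxide from 11, CH2 on the C12–C13 side | CC(C)(C)[Si](C)(C)O[C@H]1C[C@@]2(C)O[C@@H](CC=C)[C@]3(CO3)[C@@H]1C[C@H]2O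
A1 | alternative 1 | ring-expanded tricycle, C1 triisopropylsilyl ether and C13 chloroacetate | CC(C)[Si](C(C)C)(C(C)C)O[C@H]1C[C@@]2(C)O[C@H]3C[C@H](Br)C(C)(C)O[C@@]3(C)[C@@H]1C[C@H]2OC(=O)CCl
A2 | alternative 1 | cineole-type ether with C5 mesylate, C7 bromide and C8 hydroxyl | CC(C)[Si](C(C)C)(C(C)C)O[C@H]1C[C@@]2(C)O[C@@](C)([C@H](OS(C)(=O)=O)C[C@H](Br)C(C)(C)O)[C@@H]1C[C@H]2OC(=O)CCl
A3 | alternative 2 | 6-hydroxy-2,6-dimethyl-2H-pyran-3(6H)-one on the cyclohexene | COc1ccc(cc1)CO[C@H]2CC(C)=CC[C@H]2[C@]3(C)O[C@@](C)(O)C=CC3=O
A4 | alternative 2 | 5-methylfuryl tertiary carbinol | COc1ccc(cc1)CO[C@H]2CC(C)=CC[C@H]2[C@](C)(O)c3ccc(C)o3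
A5 | alternative 3 | bridged oxepanone, C13 triisopropylsilyl ether of 11 | CC(C)(C)[Si](C)(C)O[C@H]1C[C@@]2(C)O[C@@H](CC=C)C(=O)[C@@H]1C[C@H]2O[Si](C(C)C)(C(C)C)C(C)C
A6 | alternative 3 | diazoketone with C3 allyl ether | CC(C)(C)[Si](C)(C)O[C@H]1C[C@@](C)(OCC=C)[C@H](O[Si](C(C)C)(C(C)C)C(C)C)C[C@H]1C(=O)C=[N+]=[N-]
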